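**Plan**

- Locants (daucane): C1 methyl-bearing fusion carbon, C2/C3 five-ring CH2, C4 carbinol carbon, C5 fusion CH, C6 isovalerate carbon, C7 CH2, C8(Me)–C9 epoxide carbons, C10 acetate carbon; α is the face of H5, β the face of the C1 methyl.
- Retrosynthesis: remove the C10 acetate and the C8–C9 epoxide oxygen (back to the C10 ketone with C8=C9), then cut C9–C10 and C8–C9 to take C9 out of the seven-membered ring. This is possible because in ring C1–C10–C9–C8–C7–C6–C5 the oxygenated C10 sits between quaternary C1 and methyl-bearing C8 with only the CH C9 in between, i.e. a 2,6-dimethylcyclohexanone (ring C1–C10–C8–C7–C6–C5) plus one inserted carbon.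
- Further cuts: C6–O, C4–isopropyl, the five-ring bond C2–C3 (aldol), and at C1 the bonds to C2 and to the methyl group, which leads to (R)-carvone.
- Forward: the six-membered ring is that of carvone; C1 is made quaternary by two α′-alkylations; the five-membered ring closes by aldol condensation; isopropyl is added at C4 and oxygen at C6; the six-membered ring is then enlarged to the seven-membered ring; reduction with inversion, epoxidation and acetylation finish the synthesis.
- Stereochemistry: C5 is the carvone centre; C1 by allylation anti to the C5 substituent (trans fusion); C4 by α-face addition opposite the C1 methyl; C6 by α-face [4+2] addition of singlet oxygen; C10 by hydride reduction then Mitsunobu inversion; C8/C9 by epoxidation directed by the 10α-hydroxyl.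

Key step: step 12

Assumption: hydride is taken to attack the C10 ketone anti to the C1 methyl, so the reduction should give the 10β-alcohol and an inversion is planned.

**Route**

Step 1
Reactants: 1 (R)-carvone; 2 iodomethane
Product: 3 α′-methylcarvone, mainly the epimer with the new methyl trans to the isopropenyl group
Conditions: lithium diisopropylamide, THF, −78 °C; MeI, −78 to 0 °C
Reagents that add atoms: iodomethane, CI
Why: Kinetic deprotonation at the α′-CH2 gives the cross-conjugated lithium enolate, which is methylated by SN2 (enolate alkylation) mainly anti to the C5 isopropenyl group; the new C1 centre need not be controlled because it becomes an enolate carbon again in step 2.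

Step 2
Reactants: 3 α′-methylcarvone; 4 allyl bromide
Product: 5 α′-allyl-α′-methylcarvone, allyl trans and methyl cis to the isopropenyl group
Conditions: lithium diisopropylamide, THF, −78 °C; allyl bromide, −78 °C to rt
Reagents that add atoms: allyl bromide, C=CCBr
Why: Second enolate alkylation at the same carbon: the tetrasubstituted lithium enolate is attacked by the allyl halide on the face opposite the adjacent isopropenyl group, so the allyl group (future C2) is set trans and the C1 methyl cis to the C5 substituent, which fixes quaternary C1 and later the trans ring fusion.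

Step 3
Reactants: 5 α′-allyl-α′-methylcarvone
Product: 6 (E)-propenyl isomer of 5
Conditions: RuHCl(CO)(PPh3)3 (cat.), toluene, 80 °C
Reagents that add atoms: none
Why: Metal hydride-catalysed alkene isomerisation (hydrometalation then β-hydride elimination) shifts the monosubstituted double bond into the more stable internal position next to C1, while the more hindered 1,1-disubstituted isopropenyl group and the conjugated enone are expected to be left alone; the E/Z outcome does not matter.

Step 4
Reactants: 6 (E)-propenyl isomer of 5; 7 ozone
Product: 8 keto aldehyde (formyl on C1, acetyl on C5, trans), used crude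
Conditions: O3, CH2Cl2/MeOH, −78 °C, dye indicator; then Me2S, −78 °C to rt
Reagents that add atoms: ozone, [O-][O+]=O
Why: Ozonolysis with reductive work-up cleaves the two isolated, electron-rich double bonds (propenyl to the C2 aldehyde on C1, isopropenyl to the C4 methyl ketone on C5) faster than the electron-poor conjugated C7=C8 bond, and titration to the dye end point should keep the enone and all stereocentres intact.

Step 5
Reactants: 8 keto aldehyde
Product: 9 trans-fused bicyclic dienedione (C4 ketone with C2=C3, C10 ketone with C7=C8)
Conditions: piperidine (cat.), AcOH (cat.), toluene, 60 °C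
Reagents that add atoms: none
Why: Intramolecular aldol condensation of a 1,4-keto aldehyde under mild amine–acid catalysis: the aldehyde on quaternary C1 cannot enolise, the methyl group of the ketone (C3) is the only carbon that can reach it through a five-membered transition state, and dehydration gives the cyclopentenone with the trans relationship at C1/C5 from step 2 untouched.

Step 6
Reactants: 9 trans-fused bicyclic dienedione
Product: 10 trans-fused enedione (C2–C3 saturated, C7=C8 kept)
Conditions: H2 (1 atm), RhCl(PPh3)3 (cat.), toluene/EtOH, rt
Reagents that add atoms: none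
Why: Homogeneous hydrogenation with RhCl(PPh3)3 is governed by alkene substitution, so the cis-disubstituted C2=C3 bond should be saturated while the trisubstituted α-methyl enone bond C7=C8 stays, in analogy to the selective 1,2-saturation of steroidal 1,4-dien-3-ones; the neutral medium does not enolise C5 and no stereocentre is formed.

Step 7
Reactants: 10 trans-fused enedione; 11 isopropylmagnesium chloride
Product: 12 tertiary alcohol (4β-OH, 4α-isopropyl)
Conditions: i-PrMgCl, CeCl3, THF, −78 °C; aq. NH4Cl
Reagents that add atoms: isopropylmagnesium chloride, CC(C)[Mg]Cl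
Why: Carbonyl addition of the weakly basic organocerium reagent i-PrCeCl2 to the cyclopentanone C4, far less hindered than the conjugated C10 carbonyl next to quaternary C1; the reagent should approach from the α face, away from the β C1 methyl that is 1,3 to C4, giving 4β-OH/4α-isopropyl without enolisation toward C5.

Step 8
Reactants: 12 tertiary alcohol; 13 trimethylsilyl trifluoromethanesulfonate
Product: 14 bis-silyl dienol ether (C10(OSiMe3)=C8–C7=C6, 4β-OSiMe3)
Conditions: Me3SiOTf, Et3N, CH2Cl2, 0 °C
Reagents that add atoms: trimethylsilyl trifluoromethanesulfonate, C[Si](C)(C)OS(=O)(=O)C(F)(F)F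
Why: Soft enolisation with silyl triflate and amine: because C1 is quaternary the enone can only lose a γ-hydrogen from C6, giving the 1-siloxy-1,3-diene, and the tertiary C4 alcohol is silylated in the same operation (O-silylation).

Step 9
Reactants: 14 bis-silyl dienol ether; 15 dioxygen
Product: 17 6α-hydroxy enone, via endoperoxide 16 (not isolated)
Conditions: O2, visible light, tetraphenylporphyrin (cat.), CH2Cl2, −78 °C; then thiourea, MeOH, −78 °C to rt
Reagents that add atoms: dioxygen, O=O
Why: Photosensitised [4+2] cycloaddition of singlet oxygen to the ring-locked s-cis diene should join oxygen to C6 and C10 from the α face, opposite the pseudo-axial C1 methyl, and thiourea reduction of the O–O bond followed by collapse of the C10 silyl hemiketal returns the enone with the new 6α-hydroxyl cis to H5.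

Step 10
Reactants: 17 6α-hydroxy enone; 18 isovaleryl chloride
Product: 19 6α-isovalerate enone
Conditions: isovaleryl chloride, pyridine, 4-dimethylaminopyridine (cat.), CH2Cl2, 0 °C to rt
Reagents that add atoms: isovaleryl chloride, CC(C)CC(=O)Cl
Why: Esterification of the only free hydroxyl with the acid chloride under nucleophilic catalysis, with retention at C6; the tertiary C4 oxygen is blocked as its silyl ether.

Step 11
Reactants: 19 6α-isovalerate enone; 20 chlorotrimethylsilane
Product: 21 trans-hydrindanone C10 trimethylsilyl enol ether (C10=C8)
Conditions: LiBH(s-Bu)3, THF, −78 °C; then Me3SiCl, Et3N, −78 to 0 °C; non-aqueous work-up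
Reagents that add atoms: chlorotrimethylsilane, C[Si](C)(C)Cl
Why: Conjugate reduction: the bulky trialkylborohydride cannot reach the C10 carbonyl beside quaternary C1 and should deliver hydride to the unsubstituted β-carbon C7, and O-silylation of the resulting enolate gives the C10=C8 silyl enol ether, the only regioisomer possible; the ester does not react at −78 °C.

Step 12
Reactants: 21 trans-hydrindanone C10 trimethylsilyl enol ether; 22 diiodomethane
Product: 25 hydroazulenone (C10 ketone, C8=C9), via siloxycyclopropane 23 (not isolated), via β-chloro ketone 24 (not isolated)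
Conditions: Et2Zn, CH2I2, CH2Cl2, 0 °C to rt; then FeCl3, DMF, 0 °C; then NaOAc, MeOH, 40 °C
Reagents that add atoms: diiodomethane, ICI
Why: The zinc carbenoid formed from Et2Zn and CH2I2 (Furukawa variant of the Simmons–Smith reaction) transfers CH2 in a concerted [2+1] addition to the electron-rich C10=C8 enol ether, closing the three-membered ring and making the C9–C10 and C8–C9 bonds. FeCl3 (trivalent iron) then removes one electron from the siloxycyclopropane, the silyl group leaves as Me3SiCl, and the resulting C10 oxy radical cleaves the C10–C8 bond shared by the three- and six-membered rings, so the seven-membered ring arises by fragmentation (ring enlargement) and not by a cyclisation. The tertiary C8 radical takes chlorine from a second FeCl3, and NaOAc eliminates HCl from the β-chloro ketone through the acidic C9 hydrogens to give the conjugated C8=C9 enone. This is the Saegusa–Ito one-carbon ring expansion of cyclic silyl enol ethers, known for 2-methyl-substituted siloxycyclohexenes. No new stereocentre survives, since C8 and C9 end as sp2 carbons and C10 as a carbonyl, so the face of carbene transfer is irrelevant. The step needs the enol ether on the C8 side and cleavage of the internal rather than an external cyclopropane bond: the first is fixed because C1 is quaternary, the second by the stability of the tertiary, methyl-bearing C8 radical and the relief of ring strain, and the ester and silyl ether should tolerate the carbenoid and FeCl3 in DMF.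

Step 13
Reactants: 25 hydroazulenone
Product: 26 10β-allylic alcohol
Conditions: NaBH4, CeCl3·7H2O, MeOH, −78 to −20 °C
Reagents that add atoms: none
Why: Luche 1,2-reduction: the cerium-activated borohydride attacks the carbonyl carbon of the β,β-disubstituted enone and should come from the α face, anti to the C1 methyl that stands perpendicular to the carbonyl plane, so the 10β-alcohol is expected; the ester is not reduced at low temperature.

Step 14
Reactants: 26 10β-allylic alcohol; 27 formic acid
Product: 29 10α-allylic alcohol, via 10α-formate 28 (not isolated)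
Conditions: PPh3, diisopropyl azodicarboxylate, HCO2H, THF, 0 °C to rt; then KHCO3 (cat.), MeOH, 0 °C
Reagents that add atoms: formic acid, O=CO (supplies the C10 oxygen)
Why: Mitsunobu reaction: the oxyphosphonium group at C10 is displaced by formate in an SN2 process with inversion from the open α face, assisted by the adjacent C8=C9 π bond at this neopentyl-type allylic carbon, and mild base-catalysed methanolysis should remove the formyl group selectively to leave the 10α-alcohol.

Step 15
Reactants: 29 10α-allylic alcohol; 30 tert-butyl hydroperoxide
Product: 31 8α,9α-epoxy-10α-alcohol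
Conditions: VO(acac)2 (cat.), t-BuOOH, CH2Cl2, 0 °C to rt
Reagents that add atoms: tert-butyl hydroperoxide, CC(C)(C)OO
Why: Hydroxyl-directed epoxidation: the allylic alcohol binds the vanadium alkylperoxide and oxygen is delivered to C8=C9 on the face of the hydroxyl, so C8 and C9 are set α, cis to the C10 oxygen, while the esters and silyl ether do not take part.

Step 16
Reactants: 31 8α,9α-epoxy-10α-alcohol; 32 acetic anhydride
Product: 33 10α-acetate (4β-OSiMe3 still in place)
Conditions: Ac2O, pyridine, 4-dimethylaminopyridine (cat.), CH2Cl2, 0 °C to rt
Reagents that add atoms: acetic anhydride, CC(=O)OC(C)=O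
Why: Acylation of the secondary C10 alcohol with retention of configuration; the tertiary C4 oxygen is still silylated and the epoxide is stable to the basic medium.

Step 17
Reactants: 33 10α-acetate
Product: 34 CNP0137153.1
Conditions: Bu4NF, AcOH, THF, 0 °C
Reagents that add atoms: none
Why: Fluoride-mediated desilylation (Si–F bond formation) frees the tertiary C4 alcohol, the acetic acid buffer keeping the esters and the trisubstituted epoxide intact; no stereocentre is involved.

**Compound list**

1 | (R)-carvone | CC(=C)[C@@H]1CC=C(C)C(=O)C1 | starting material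
2 | iodomethane | CI | starting material
3 | α′-methylcarvone, (5R)-2,6-dimethyl-5-(prop-1-en-2-yl)cyclohex-2-en-1-one, major epimer shown (new methyl trans to isopropenyl; minor epimer carried along) | O=C1C(C)=CC[C@@H](C(C)=C)[C@@H]1C | intermediate
4 | allyl bromide | C=CCBr | starting material
5 | α′-allyl-α′-methylcarvone, 6-allyl-2,6-dimethyl-5-(prop-1-en-2-yl)cyclohex-2-en-1-one, allyl trans and methyl cis to isopropenyl | O=C1C(C)=CC[C@@H](C(C)=C)[C@]1(C)CC=C | intermediate
6 | propenyl isomer, 2,6-dimethyl-6-[(E)-prop-1-enyl]-5-(prop-1-en-2-yl)cyclohex-2-en-1-one, configuration as in 5 | O=C1C(C)=CC[C@@H](C(C)=C)[C@]1(C)/C=C/C | intermediate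
7 | ozone | [O-][O+]=O | starting material
8 | keto aldehyde, 6-acetyl-1,3-dimethyl-2-oxocyclohex-3-ene-1-carbaldehyde, formyl trans to acetyl | O=C1C(C)=CC[C@@H](C(C)=O)[C@]1(C)C=O | intermediate
9 | trans-fused bicyclic dienedione: C10 ketone with C7=C8 in the six-membered ring, C4 ketone with C2=C3 in the five-membered ring, C1 methyl β, H5 α | O=C1C(C)=CC[C@@H]2[C@]1(C)C=CC2=O | intermediate
10 | trans-fused enedione: as 9 with C2–C3 saturated | O=C1C(C)=CC[C@@H]2[C@]1(C)CCC2=O | intermediate
11 | isopropylmagnesium chloride | CC(C)[Mg]Cl | starting material
12 | tertiary alcohol: 4β-hydroxy-4α-isopropyl trans-hydrindenone (C10 ketone, C7=C8) | O=C1C(C)=CC[C@@H]2[C@]1(C)CC[C@@]2(O)C(C)C | intermediate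
13 | trimethylsilyl trifluoromethanesulfonate | C[Si](C)(C)OS(=O)(=O)C(F)(F)F | starting material
14 | bis-silyl dienol ether: C10(OSiMe3)=C8(Me)–C7=C6 diene, 4β-OSiMe3 | C[Si](C)(C)OC1=C(C)C=C[C@@H]2[C@]1(C)CC[C@@]2(O[Si](C)(C)C)C(C)C | intermediate
15 | dioxygen | O=O | starting material
16 | endoperoxide: O–O bridge from C6 to C10 on the α face, C10 also bearing OSiMe3, C7=C8 | C[Si](C)(C)O[C@@]12OO[C@@H](C=C1C)[C@@H]1[C@]2(C)CC[C@@]1(O[Si](C)(C)C)C(C)C | intermediate
17 | 6α-hydroxy enone: C10 ketone, C7=C8, 6α-OH, 4β-OSiMe3 | O=C1C(C)=C[C@H](O)[C@@H]2[C@]1(C)CC[C@@]2(O[Si](C)(C)C)C(C)C | intermediate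
18 | isovaleryl chloride (3-methylbutanoyl chloride) | CC(C)CC(=O)Cl | starting material
19 | 6α-isovalerate enone: as 17 with the C6 oxygen acylated | O=C1C(C)=C[C@H](OC(=O)CC(C)C)[C@@H]2[C@]1(C)CC[C@@]2(O[Si](C)(C)C)C(C)C | intermediate
20 | chlorotrimethylsilane | C[Si](C)(C)Cl | starting material
21 | trans-hydrindanone C10 trimethylsilyl enol ether (C10=C8), 6α-isovalerate, 4β-OSiMe3 | C[Si](C)(C)OC1=C(C)C[C@H](OC(=O)CC(C)C)[C@@H]2[C@]1(C)CC[C@@]2(O[Si](C)(C)C)C(C)C | intermediate
22 | diiodomethane | ICI | starting material
23 | siloxycyclopropane: CH2 (C9) bridging C10(OSiMe3) and C8(Me) of 21, configuration at C8/C10 not defined | C[Si](C)(C)OC12CC1(C)C[C@H](OC(=O)CC(C)C)[C@@H]1[C@]2(C)CC[C@@]1(O[Si](C)(C)C)C(C)C | intermediate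
24 | β-chloro ketone: hydroazulenone with C10 ketone, C9H2, C8(Cl)(Me), C8 configuration not defined | O=C1CC(C)(Cl)C[C@H](OC(=O)CC(C)C)[C@@H]2[C@]1(C)CC[C@@]2(O[Si](C)(C)C)C(C)C | intermediate
25 | hydroazulenone: C10 ketone conjugated with C8=C9, 6α-isovalerate, 4β-OSiMe3, C1 methyl β, H5 α | O=C1C=C(C)C[C@H](OC(=O)CC(C)C)[C@@H]2[C@]1(C)CC[C@@]2(O[Si](C)(C)C)C(C)C | intermediate
26 | 10β-allylic alcohol (OH cis to the C1 methyl), C8=C9 | O[C@H]1C=C(C)C[C@H](OC(=O)CC(C)C)[C@@H]2[C@]1(C)CC[C@@]2(O[Si](C)(C)C)C(C)C | intermediate
27 | formic acid | O=CO | starting material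
28 | 10α-formate, C8=C9 | O=CO[C@@H]1C=C(C)C[C@H](OC(=O)CC(C)C)[C@@H]2[C@]1(C)CC[C@@]2(O[Si](C)(C)C)C(C)C | intermediate
29 | 10α-allylic alcohol, C8=C9 | O[C@@H]1C=C(C)C[C@H](OC(=O)CC(C)C)[C@@H]2[C@]1(C)CC[C@@]2(O[Si](C)(C)C)C(C)C | intermediate
30 | tert-butyl hydroperoxide | CC(C)(C)OO | starting material
31 | 8α,9α-epoxy-10α-alcohol, 6α-isovalerate, 4β-OSiMe3 | O[C@@H]1[C@@H]2O[C@]2(C)C[C@H](OC(=O)CC(C)C)[C@@H]2[C@]1(C)CC[C@@]2(O[Si](C)(C)C)C(C)C | intermediate
32 | acetic anhydride | CC(=O)OC(C)=O | starting material
33 | 10α-acetate of 31 | CC(=O)O[C@@H]1[C@@H]2O[C@]2(C)C[C@H](OC(=O)CC(C)C)[C@@H]2[C@]1(C)CC[C@@]2(O[Si](C)(C)C)C(C)C | intermediate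
34 | CNP0137153.1, 10α-acetoxy-8α,9α-epoxy-4β-hydroxy-6α-isovaleryloxydaucane | CC(=O)O[C@@H]1[C@@H]2O[C@]2(C)C[C@H](OC(=O)CC(C)C)[C@@H]2[C@]1(C)CC[C@@]2(O)C(C)C | target

**Step count**

Total: 17 steps. Longest linear sequence: 17 steps, from (R)-carvone 1 to 34.

**Steps most likely to fail**

Step 9 (oxygen at C6). The oxygen transfer may be misdirected: ene-type attack at the C10=C8 enol ether, addition from the β face, or hydrolysis of the dienol ether before it reacts. The fallback sets out from 14 and returns at 17. The dienol ether is cleaved with MeLi (THF, −78 °C) to the lithium dienolate, which is protonated kinetically at C8 with AcOH at −78 °C to give the β,γ-unsaturated ketone F2 (C6=C7). Epoxidation of this isolated double bond with mCPBA/NaHCO3 should occur from the α face, opposite the C1 methyl, to give the 6α,7α-epoxy ketone F3. DBU (CH2Cl2, 0 °C) then opens the epoxide by E1cB elimination through the C8 hydrogen and gives 17.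

Step 14 (inversion at C10). Substitution at the neopentyl-type allylic carbon may not take place, or ionisation may lead to allylic transposition to C8 or to diene formation. The fallback sets out from 25 and returns at 29, replacing steps 13 and 14. It is a Corey–Bakshi–Shibata reduction of the enone with catecholborane (toluene, −78 °C) under control of the 2-methyl oxazaborolidine enantiomer that delivers hydride to the β face; this should be the (S)-catalyst if quaternary C1 acts as the large flank in the usual model. Reagent control thus replaces substitution, and no compound outside the compound list is made (F0).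

Step 5 (five-ring closure). C5 may epimerise through the enol or enamine of the C4 ketone, which would lead to the cis-fused bicycle, or the formyl group may be lost by retro-Claisen cleavage of the β-keto aldehyde. The fallback sets out from 8 and returns at 9. The methyl ketone is converted into its kinetic boron enolate (Bu2BOTf, i-Pr2NEt, CH2Cl2, −78 °C), which adds to the aldehyde in a directed aldol addition to give the β-hydroxy ketone F1 (hydroxyl on C2). Syn-dehydration with methyl N-(triethylammoniosulfonyl)carbamate (benzene, 50 °C) then gives 9 without an equilibrating base.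

**Further compounds**

F1 | step 5 | β-hydroxy ketone: trans-fused aldol adduct with C2–OH, C4 ketone, C10 ketone, C7=C8 (C2 configuration not defined) | O=C1C(C)=CC[C@@H]2[C@]1(C)C(O)CC2=O
F2 | step 9 | β,γ-unsaturated ketone: C10 ketone, C8–H, C6=C7, 4β-OSiMe3 (C8 configuration not defined) | O=C1C(C)C=C[C@@H]2[C@]1(C)CC[C@@]2(O[Si](C)(C)C)C(C)C
F3 | step 9 | 6α,7α-epoxy ketone: C10 ketone, C8–H, 4β-OSiMe3 | O=C1C(C)[C@@H]3O[C@@H]3[C@@H]2[C@]1(C)CC[C@@]2(O[Si](C)(C)C)C(C)C
F0 | step 14 | none | none
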